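**Plan**

- Retrosynthesis, in quinone numbering: remove the C1 oxygen, restore a carboxyl on C3 to give a 6-nonadecylsalicylate, then cut ring bond C2–C3, then C5–C6, then C1–C2.
- Enabling feature: in the quinone ring the chain-bearing C2 and the oxygenated C4 are meta, with unsubstituted C3 between them. This is the footprint of a 6-alkylsalicylate whose carboxyl sat on C3; the C1 oxygen lies para to C4 and can be added last.
- Forward: the chain is joined linearly (C20 acid + malonate, then acetoacetate dianion + aldehyde). The ketone is unmasked and the benzene ring, the only ring, closes in one aldol–aromatisation.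
- End game: ester hydrolysis, decarboxylation and para-oxidation of the phenol.
- Stereochemistry: the target is achiral. The one carbinol centre on the route is racemic and is erased on aromatisation.

Key step: step 6

Remark: the target has no stereogenic centre and no stereogenic double bond, so the single-enantiomer requirement is met by the achiral compound itself and no enantiocontrol is needed.

**Route**

Step 1
Reactants: 1 arachidic acid (icosanoic acid); 2 potassium methyl malonate
Product: 4 methyl 3-oxodocosanoate, via 1-icosanoylimidazole 3 (not isolated)
Conditions: CDI, THF, 40 °C; then 2, MgCl2, Et3N, MeCN/THF, rt → 45 °C; 1 M HCl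
Reagents that add atoms: none
Why: Masamune–Brooks homologation, in which the acyl imidazolide C-acylates the magnesium enolate of the malonate half-ester and the acylmalonate decarboxylates on acidic work-up to the β-keto ester, a reaction routinely applied to fatty acids.

Step 2
Reactants: 4 methyl 3-oxodocosanoate
Product: 5 methyl 2-(2-nonadecyl-1,3-dioxolan-2-yl)acetate
Conditions: HOCH2CH2OH, TsOH·H2O (cat.), toluene, reflux, Dean–Stark
Reagents that add atoms: ethylene glycol, OCCO
Why: Acid-catalysed dioxolane formation with azeotropic removal of water is the standard protection of a β-keto ester ketone and leaves the methyl ester untouched.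

Step 3
Reactants: 5 methyl 2-(2-nonadecyl-1,3-dioxolan-2-yl)acetate
Product: 6 2-(2-nonadecyl-1,3-dioxolan-2-yl)acetaldehyde
Conditions: DIBAL-H (1.05 equiv), CH2Cl2 (dilute), −78 °C; aq. Rochelle salt
Reagents that add atoms: none
Why: Partial DIBAL-H reduction of an ester, in which the aluminium hemiacetal is stable at −78 °C (helped by chelation to a dioxolane oxygen) and releases the aldehyde only on work-up, while the ketal is inert to hydride.

Step 4
Reactants: 6 2-(2-nonadecyl-1,3-dioxolan-2-yl)acetaldehyde; 7 methyl acetoacetate
Product: 9 methyl 5-hydroxy-6-(2-nonadecyl-1,3-dioxolan-2-yl)-3-oxohexanoate (racemic), via methyl acetoacetate dianion 8 (not isolated)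
Conditions: 7, LDA (2.1 equiv), THF, 0 °C; then 6, −78 → −40 °C; AcOH
Reagents that add atoms: none
Why: Acetoacetate dianion aldol (Weiler dianion chemistry), in which the more reactive terminal carbanion adds to the aldehyde and the β-keto ester enolate remains as a spectator; the carbinol forms as a racemate, which is immaterial because this centre is later destroyed, and the ketal is stable to base.

Step 5
Reactants: 9 methyl 5-hydroxy-6-(2-nonadecyl-1,3-dioxolan-2-yl)-3-oxohexanoate
Product: 10 methyl 5-hydroxy-3,7-dioxohexacosanoate (racemic)
Conditions: 1 M aq. HCl, THF, 0 °C → rt; neutral work-up, used promptly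
Reagents that add atoms: water, O
Why: Acid-catalysed hydrolysis of a dialkyl ketone dioxolane proceeds in dilute acid at room temperature, conditions under which a methyl ester and a β-hydroxy ketone are expected to survive if exposure is kept short.

Step 6
Reactants: 10 methyl 5-hydroxy-3,7-dioxohexacosanoate
Product: 13 methyl 2-hydroxy-6-nonadecylbenzoate, via cyclic aldol 11 (not isolated), via hydroxy enone ester 12 (not isolated)
Conditions: TiCl4 (2.5 equiv), pyridine (5 equiv), THF, 0 °C → rt; then TsOH·H2O (cat.), toluene, 80 °C
Reagents that add atoms: none
Why: Titanium chelation enolises only the C2 methylene between the ester and the C3 ketone, and this enolate adds to the titanium-activated C7 ketone to form the C2–C7 bond and close the six-membered carbocycle (11) in a favoured 6-exo-trig closure (6-enolexo through the ester-enolate form). Pyridine-assisted loss of the tertiary titanium alkoxide gives the Knoevenagel enone 12; under TsOH the remaining ring hydroxyl (old C5) is lost through enolisation of the ring ketone and the resulting cyclohexadienone tautomerises to the phenol, the gain of aromaticity making the sequence irreversible. The closest known reaction types are the TiCl4/pyridine Knoevenagel condensation of ketones with β-keto esters (Lehnert variant), the ring-closing stage of the TiCl4-mediated [3+3] cycloaromatisation of 1,3-bis(silyloxy)dienes with β-keto acetals, which passes through a 5-alkoxy-3,7-dioxo ester, and the biomimetic aldol aromatisation of 3,5,7-triketo esters to resorcylates. No stereocentre is set, since the C5 carbinol and the transient ring centres of 11 and 12 all vanish on aromatisation. The step needs C2-to-C7 aldolisation to run ahead of δ-lactonisation, retro-aldol cleavage and dehydration at C5; this is secured because only the 1,3-dicarbonyl unit is enolised under these soft conditions, no free alkoxide is present, closure from C4 or C6 would give a four-membered ring, and the C3 carbonyl is tied up in the chelate so that C8 has no partner.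

Step 7
Reactants: 13 methyl 2-hydroxy-6-nonadecylbenzoate
Product: 14 2-hydroxy-6-nonadecylbenzoic acid
Conditions: KOH, DMSO/H2O, 90 °C; then 2 M HCl
Reagents that add atoms: potassium hydroxide, [K+].[OH-]
Why: Saponification of a hindered, hydrogen-bonded 2,6-disubstituted salicylate needs hot hydroxide in a dipolar solvent, and nothing else in the molecule is base-sensitive.

Step 8
Reactants: 14 2-hydroxy-6-nonadecylbenzoic acid
Product: 15 3-nonadecylphenol
Conditions: neat melt, 190–200 °C, N2
Reagents that add atoms: none
Why: Thermal protodecarboxylation of an ortho-hydroxybenzoic acid through its ipso-protonated keto tautomer, the same reaction that converts anacardic acids into cardanols on heating.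

Step 9
Reactants: 15 3-nonadecylphenol
Product: 16 2-nonadecyl-1,4-benzoquinone
Conditions: (KSO3)2NO (2.5 equiv), aq. KH2PO4, Aliquat 336 (cat.), CH2Cl2, rt
Reagents that add atoms: Fremy's salt (potassium nitrosodisulfonate), [K+].[K+].[O]N(S(=O)(=O)[O-])S(=O)(=O)[O-]
Why: Teuber oxidation, in which one nitroxyl radical abstracts the phenolic hydrogen, a second couples through oxygen at the free para position and loss of imidodisulfonate gives the p-quinone; the meta alkyl group leaves the para position open and phase transfer brings the lipophilic phenol into contact with the reagent.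

**Compound list**

1 | arachidic acid (icosanoic acid) | CCCCCCCCCCCCCCCCCCCC(=O)O | starting material
2 | potassium methyl malonate (potassium 3-methoxy-3-oxopropanoate) | COC(=O)CC(=O)[O-].[K+] | starting material
3 | 1-icosanoylimidazole | CCCCCCCCCCCCCCCCCCCC(=O)n1ccnc1 | intermediate
4 | methyl 3-oxodocosanoate | COC(=O)CC(=O)CCCCCCCCCCCCCCCCCCC | intermediate
5 | methyl 2-(2-nonadecyl-1,3-dioxolan-2-yl)acetate | COC(=O)CC1(CCCCCCCCCCCCCCCCCCC)OCCO1 | intermediate
6 | 2-(2-nonadecyl-1,3-dioxolan-2-yl)acetaldehyde | O=CCC1(CCCCCCCCCCCCCCCCCCC)OCCO1 | intermediate
7 | methyl acetoacetate | COC(=O)CC(C)=O | starting material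
8 | methyl acetoacetate dianion (dilithium salt) | C=C([O-])C=C([O-])OC.[Li+].[Li+] | intermediate
9 | methyl 5-hydroxy-6-(2-nonadecyl-1,3-dioxolan-2-yl)-3-oxohexanoate (racemic) | COC(=O)CC(=O)CC(O)CC1(CCCCCCCCCCCCCCCCCCC)OCCO1 | intermediate
10 | methyl 5-hydroxy-3,7-dioxohexacosanoate (racemic) | COC(=O)CC(=O)CC(O)CC(=O)CCCCCCCCCCCCCCCCCCC | intermediate
11 | methyl 2,4-dihydroxy-2-nonadecyl-6-oxocyclohexane-1-carboxylate (cyclic aldol, mixture of racemic diastereomers) | COC(=O)C1C(=O)CC(O)CC1(O)CCCCCCCCCCCCCCCCCCC | intermediate
12 | methyl 4-hydroxy-2-nonadecyl-6-oxocyclohex-1-ene-1-carboxylate (hydroxy enone ester, racemic) | COC(=O)C1=C(CCCCCCCCCCCCCCCCCCC)CC(O)CC1=O | intermediate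
13 | methyl 2-hydroxy-6-nonadecylbenzoate | COC(=O)c1c(O)cccc1CCCCCCCCCCCCCCCCCCC | intermediate
14 | 2-hydroxy-6-nonadecylbenzoic acid | OC(=O)c1c(O)cccc1CCCCCCCCCCCCCCCCCCC | intermediate
15 | 3-nonadecylphenol | Oc1cccc(CCCCCCCCCCCCCCCCCCC)c1 | intermediate
16 | 2-nonadecyl-1,4-benzoquinone (2-nonadecylcyclohexa-2,5-diene-1,4-dione) | CCCCCCCCCCCCCCCCCCCC1=CC(=O)C=CC1=O | target

**Totals**

Total step count: 9
Longest linear sequence: 9 steps (from 1 to 16)

**Steps most likely to fail**

Step 6. Dehydration at C5 or δ-lactonisation of the hydroxy ester may run ahead of the C2–C7 aldol, or the cyclised material may stop short of full aromatisation. The fallback builds the same ring by a [3+3] cycloaromatisation that never isolates the linear chain. It sets out from 1, which is converted with CDI and N,O-dimethylhydroxylamine hydrochloride into N-methoxy-N-methylicosanamide F1. Addition of ethynylmagnesium bromide in THF at 0 °C with a cold acidic quench gives docos-1-yn-3-one F2. Conjugate addition of methanol with catalytic DABCO gives (E)-1-methoxydocos-1-en-3-one F3. Treatment of F3 with commercial 1-methoxy-1,3-bis(trimethylsilyloxy)buta-1,3-diene and TiCl4 in CH2Cl2 from −78 °C to rt should add the diene terminus to the methoxy-bearing carbon and close the ring from the central carbon of the diene onto the ketone. The same ring bond is formed, with loss of methanol and water, and the route is rejoined at 13.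

Step 5. Acid-promoted loss of water from the β-hydroxy ketone, or uncontrolled condensation, may occur while the dioxolane is being hydrolysed. The fallback sets out from 9 and keeps the C5 oxygen capped until the ring is closed. Silylation with TBSCl and imidazole in DMF gives methyl 5-(tert-butyldimethylsilyloxy)-6-(2-nonadecyl-1,3-dioxolan-2-yl)-3-oxohexanoate F4. Hydrolysis of the dioxolane with PPTS in wet acetone gives methyl 5-(tert-butyldimethylsilyloxy)-3,7-dioxohexacosanoate F5. F5 is then submitted to the titanium-mediated cyclisation and acid stage of step 6, in which the silanol is expelled in place of water, and the route is rejoined at 13.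

Step 4. The strongly basic dianion may deprotonate the α-methylene of the aldehyde, after which β-elimination opens the dioxolane, in competition with carbonyl addition. The fallback sets out from 6 and replaces the dianion by a base-free vinylogous Mukaiyama aldol. Commercial 1-methoxy-1,3-bis(trimethylsilyloxy)buta-1,3-diene is added to 6 with BF3·OEt2 in CH2Cl2 at −78 °C, and mild acidic work-up removes the silyl groups. This detour makes no new compound (F0) and rejoins the route at 9.

**Further compounds**

F1 | step 6 | N-methoxy-N-methylicosanamide | CCCCCCCCCCCCCCCCCCCC(=O)N(C)OC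
F2 | step 6 | docos-1-yn-3-one | C#CC(=O)CCCCCCCCCCCCCCCCCCC
F3 | step 6 | (E)-1-methoxydocos-1-en-3-one | CO/C=C/C(=O)CCCCCCCCCCCCCCCCCCC
F4 | step 5 | methyl 5-(tert-butyldimethylsilyloxy)-6-(2-nonadecyl-1,3-dioxolan-2-yl)-3-oxohexanoate (racemic) | COC(=O)CC(=O)CC(O[Si](C)(C)C(C)(C)C)CC1(CCCCCCCCCCCCCCCCCCC)OCCO1
F5 | step 5 | methyl 5-(tert-butyldimethylsilyloxy)-3,7-dioxohexacosanoate (racemic) | COC(=O)CC(=O)CC(O[Si](C)(C)C(C)(C)C)CC(=O)CCCCCCCCCCCCCCCCCCC
F0 | step 4 | none | none
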